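## Structural features

Marchantin H is an achiral, 18-membered macrocyclic bis(bibenzyl): four benzene rings are joined head to tail by two diaryl ether oxygens and two CH2CH2 bridges. Ring A is a 1,2,4-trisubstituted phenol whose OH lies para to its bridge carbon and ortho to the ether oxygen leading to ring B. Ring B is a para-phenylene; ring C carries its bridge at C1, the ether oxygen to ring D at C2 and a catechol at C3/C4; ring D is a meta-phenylene tied back to ring A by the second ethylene bridge. There is no stereocentre and no configurationally stable axis, so no stereochemical relationship has to be controlled. The fragile functions are the three free phenols, above all the air-sensitive catechol of ring C, and they are carried as methyl ethers to the last step. The real difficulties are the diaryl ether at C2 of ring C, which is flanked by a methoxy group and a benzylic carbon, and the closure of an 18-membered ring containing a rigid para-phenylene unit. The key step uses the B–C bridge, ring B–CH2–CH2–ring C: the carbon bonded to ring B enters as carbon monoxide between the C–B bond of a ring B arylboronate and the benzylic C–Cl bond on C1 of ring C. The ring therefore closes by C–C bond formation far from the congested ether, and the ketone left behind is reduced away.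

## Logic of the disconnections

18 to 17. The three O–CH3 bonds (one on ring A, two on ring C) are added in the retrosynthetic sense. The phenols would interfere with copper, palladium and base in earlier steps, and the methyl groups are already present in 3 and 9, so no protection step is spent. The demand on the forward step is cleavage of three alkyl aryl ethers without harm to the two diaryl ethers; BBr3 meets it because it needs an sp3 carbon for bromide attack.

17 to 16. A carbonyl group is placed on the bridge carbon bonded to ring B. This is the footprint of the carbon delivered as 15 and it does not alter the skeleton. The forward step must deoxygenate an aryl ketone without touching aryl ethers; ionic hydrogenation with Et3SiH in CF3CO2H does this.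

16 to 14 and 15. The C(ring B)–C(=O) and C(=O)–CH2(ring C) bonds are cut. This opens the macrocycle to an open chain in which both diaryl ethers and the D–A bridge are already in place, and one bridge carbon becomes a gas. The forward step needs CO uptake by the benzylpalladium species before the boronate transmetalates, and ring closure in preference to chain growth. It also requires that 14 holds a benzylic chloride and an arylboronate side by side.

14 to 12 to 11. The C–Cl bond is traced to C–OH and then to CH=O. The benzylic chloride is the most labile group of the route and would not survive a palladium borylation, so it is made last. The chlorination must spare the pinacol boronate and give material clean enough to use without chromatography.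

11 to 10. The C–B bond on ring B is traced to a C–Cl bond. A chloride is chosen as the latent boron site because it is inert to copper, ylide and diimide chemistry. The forward step must therefore borylate an electron-rich aryl chloride in the presence of an aldehyde.

10 to 8 and 9. The O–C2 bond of ring C is cut. The formyl group of 9 activates the hindered C–Br bond and later becomes the benzylic chloride carbon. Attaching 9 only at this point means that a single formyl group is present. A plan that formed this ether from a formyl-bearing ring D phenol would give a dialdehyde whose two formyl groups need opposite fates; this order avoids that problem without a protecting group. The demand is that the copper coupling leaves the ring B chloride alone.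

8 to 7 to 2 and 5. The D–A bridge is cut as a C=C bond between the two benzylic carbons. The aldehyde of 5 comes from 3 unchanged and the phenol of 2 stays free, so no protecting group is needed. The forward sequence must saturate the alkene without hydrogenolysis of the aryl chloride, which points to diimide.

5 to 3 and 4, and 2 to 1. The O–C bond to ring B is cut to a phenol and an arylboronic acid, and the C–P bond to a benzylic alcohol. Both forward steps are one-step operations on commercial materials; the O-arylation must run at room temperature so that aldehyde and chloride survive.

## Other disconnections considered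

Alternative 1: The cut is the bond between C4 of ring A and a carbonyl placed on the D–A bridge, with the precursor being the 18-membered macrolactone A1, in which the ring A oxygen is acylated by an arylacetic acid on ring D. The forward step is a para-Fries shift with AlCl3 in nitrobenzene or with CF3SO3H to give the carbocyclic hydroxy ketone A2.
- In its favour: macrolactonisation is among the most dependable ways to close an 18-membered ring. The shift frees the ring A phenol without a deprotection step. No palladium or pressurised gas is needed; on reagent simplicity it is the better plan.
- Against it: the acylium ion must find C4 of the ring it has just left. The position para to the other ring A oxygen and free positions on ring C are also nucleophilic. Intermolecular transacylation would give oligomers. Arylacetyl cations can lose CO. AlCl3 is liable to cleave a methoxy group of the vicinal pair on ring C.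
- Comparison: both plans leave a bridge ketone to be removed, so they are equal there. The chosen plan fixes the site of C–C bond formation by the position of boron, whereas A2 depends on the regiochemistry of electrophilic substitution. Step counts should be similar: ring formation takes two operations instead of one, but borylation and chlorination are saved.

Alternative 2: The cut is the O–C bond between ring C and the future ring D, made while ring D is still a cyclohexenone. The phenoxide at C2 of ring C in the seco chloroenone A3 adds to C3 of the tethered 3-chlorocyclohex-2-enone and expels chloride, giving the macrocyclic 3-aryloxycyclohexenone A4.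
- In its favour: it forms the most hindered bond of the target by addition–elimination at a vinylogous acid chloride, under mild base and without copper. On this bond it is the better plan, since the chosen route needs an Ullmann coupling in hot pyridine.
- Against it: ring D must then be made aromatic by 1,2-reduction, dehydration and dehydrogenation. The 5-substituted cyclohexane-1,3-dione with its long side chain has to be built from scratch. The hindered phenol needs a temporary protecting group.
- Comparison: the transient stereocentre at C5 of A4 is lost on aromatisation and is neutral. The polar mechanism is simpler than a three-component catalytic cycle. The step count would be clearly higher than in the chosen plan.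

Alternative 3: The cut is the ether bond between ring A and the oxygen on ring B. Tl(NO3)3, a trivalent thallium salt, would oxidise the 2,6-dibromophenol of ring A in the seco bis(phenol) A5. The oxygen of the 2,6-dichlorophenol of ring B would attack the ortho carbon, and zinc reduction of the dienone would give the macrocyclic halogenated ether A6.
- In its favour: it is biomimetic and runs at low temperature. All C–C bonds are made beforehand by routine olefination, and the ring A phenol emerges free. On mildness of the ring-closing conditions it is at least the equal of the chosen plan.
- Against it: it uses a stoichiometric, highly toxic thallium salt. Four blocking halogens must be installed and the three that remain removed by hydrogenolysis. The outcome depends on which phenol is oxidised and on O- versus C-coupling.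
- Comparison: both plans close the macrocycle in one operation. The chosen plan uses palladium catalytically but handles toxic CO, so safety is not entirely one-sided. The halogenation and dehalogenation steps make the alternative longer.

Key step: step 9

Remark: 1, 3, 4, 9 and 15, together with PPh3·HBr and B2pin2, are taken as commercial; organopalladium species inside catalytic cycles are not counted as compounds.

## Route

Step 1
Reactants: 1 3-hydroxybenzyl alcohol
Product: 2 (3-hydroxybenzyl)triphenylphosphonium bromide
Conditions: PPh3·HBr, MeCN, reflux
Reagents that add atoms: triphenylphosphine hydrobromide, [Br-].[PH+](c1ccccc1)(c1ccccc1)c1ccccc1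
Why: Acid-promoted substitution of the benzylic hydroxyl by PPh3 (protonation, loss of water, capture of the benzylic electrophile by phosphorus) is a known direct route from benzylic alcohols to phosphonium salts; the phenol is not alkylated under acidic conditions and the salt should crystallise on cooling.

Step 2
Reactants: 3 isovanillin; 4 4-chlorophenylboronic acid
Product: 5 3-(4-chlorophenoxy)-4-methoxybenzaldehyde
Conditions: Cu(OAc)2 (0.3 equiv), pyridine, 4 Å MS, CH2Cl2, O2 (1 atm), rt
Reagents that add atoms: none
Why: Chan–Lam O-arylation: the aryl group passes from boron to a divalent copper phenoxide, oxidation and reductive elimination give the diaryl ether, and O2 returns copper to the divalent state; at room temperature the aldehyde and the C–Cl bond, kept as an inert placeholder for boron, are untouched.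

Step 3
Reactants: 2 (3-hydroxybenzyl)triphenylphosphonium bromide; 5 3-(4-chlorophenoxy)-4-methoxybenzaldehyde
Product: 7 3-{2-[3-(4-chlorophenoxy)-4-methoxyphenyl]ethenyl}phenol (E/Z mixture), via phenoxide ylide 6 (not isolated)
Conditions: KOtBu (2.5 equiv), THF, 0 °C; then 5, 0 °C → rt; aq. HCl
Reagents that add atoms: none
Why: Wittig olefination with a semi-stabilised benzylic ylide; the first equivalent of base is taken by the phenol and the second forms the ylide, whose meta phenoxide is not conjugated with the ylide carbon and so leaves it nucleophilic; an E/Z mixture is acceptable because step 4 saturates the double bond.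

Step 4
Reactants: 7 3-{2-[3-(4-chlorophenoxy)-4-methoxyphenyl]ethenyl}phenol (E/Z mixture)
Product: 8 3-{2-[3-(4-chlorophenoxy)-4-methoxyphenyl]ethyl}phenol
Conditions: TsNHNH2, NaOAc, THF/H2O, reflux
Reagents that add atoms: none
Why: Diimide reduction: diimide formed by base-induced fragmentation of TsNHNH2 transfers two hydrogens concertedly to the nonpolar C=C bond only, so the aryl C–Cl bond, which is at risk under catalytic hydrogenation, is kept and both alkene isomers converge on one bibenzyl.

Step 5
Reactants: 8 3-{2-[3-(4-chlorophenoxy)-4-methoxyphenyl]ethyl}phenol; 9 2-bromo-3,4-dimethoxybenzaldehyde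
Product: 10 2-(3-{2-[3-(4-chlorophenoxy)-4-methoxyphenyl]ethyl}phenoxy)-3,4-dimethoxybenzaldehyde
Conditions: CuO, K2CO3, pyridine, reflux
Reagents that add atoms: none
Why: Ullmann diaryl ether synthesis: CuO serves as a reservoir of copper phenoxide, which substitutes the bromide of 9 because the ortho formyl group activates that position despite the flanking methoxy group; the unactivated ring B chloride is inert to ligand-free copper at this temperature, and this is the only formyl group in the molecule.

Step 6
Reactants: 10 2-(3-{2-[3-(4-chlorophenoxy)-4-methoxyphenyl]ethyl}phenoxy)-3,4-dimethoxybenzaldehyde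
Product: 11 3,4-dimethoxy-2-[3-(2-{4-methoxy-3-[4-(4,4,5,5-tetramethyl-1,3,2-dioxaborolan-2-yl)phenoxy]phenyl}ethyl)phenoxy]benzaldehyde
Conditions: B2pin2, Pd2(dba)3, XPhos, KOAc, dioxane, 100 °C
Reagents that add atoms: bis(pinacolato)diboron, CC1(C)OB(OC1(C)C)B1OC(C)(C)C(C)(C)O1
Why: Miyaura borylation of an aryl chloride: the bulky, electron-rich biarylphosphine lets zerovalent palladium add to the electron-rich C–Cl bond and acetate mediates boron transfer from B2pin2; KOAc is too weak a base to start Suzuki coupling of the product or to harm the aldehyde, and no benzylic halide is present yet.

Step 7
Reactants: 11 3,4-dimethoxy-2-[3-(2-{4-methoxy-3-[4-(4,4,5,5-tetramethyl-1,3,2-dioxaborolan-2-yl)phenoxy]phenyl}ethyl)phenoxy]benzaldehyde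
Product: 12 {3,4-dimethoxy-2-[3-(2-{4-methoxy-3-[4-(4,4,5,5-tetramethyl-1,3,2-dioxaborolan-2-yl)phenoxy]phenyl}ethyl)phenoxy]phenyl}methanol
Conditions: NaBH4, THF/EtOH, 0 °C
Reagents that add atoms: none
Why: Chemoselective borohydride reduction of the aldehyde; aryl pinacol boronates and aryl ethers are inert to NaBH4 at 0 °C.

Step 8
Reactants: 12 {3,4-dimethoxy-2-[3-(2-{4-methoxy-3-[4-(4,4,5,5-tetramethyl-1,3,2-dioxaborolan-2-yl)phenoxy]phenyl}ethyl)phenoxy]phenyl}methanol
Product: 14 2-{4-[5-(2-{3-[6-(chloromethyl)-2,3-dimethoxyphenoxy]phenyl}ethyl)-2-methoxyphenoxy]phenyl}-4,4,5,5-tetramethyl-1,3,2-dioxaborolane (seco benzylic chloride arylboronate), via chlorosulfite 13 (not isolated)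
Conditions: SOCl2 (1.1 equiv), CH2Cl2, 0 °C; volatiles removed with toluene, used crude
Reagents that add atoms: thionyl chloride, O=S(Cl)Cl
Why: Deoxychlorination through the chlorosulfite: the benzylic carbon is para to a methoxy group, so the chlorosulfite ionises and collapses to the chloride with loss of SO2 at 0 °C; pinacol boronates tolerate SOCl2 and all by-products are volatile, so the labile chloride needs no chromatography.

Step 9
Reactants: 14 seco benzylic chloride arylboronate; 15 carbon monoxide
Product: 16 macrocyclic deoxybenzoin (tri-O-methylmarchantin H with C=O on the bridge carbon bonded to ring B)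
Conditions: Pd(OAc)2 (10 mol %), PPh3 (40 mol %), powdered K3PO4 (3 equiv), H2O (10 equiv), toluene, CO (5 bar), 80 °C; 14 added by pump over 12 h to 2 mM
Reagents that add atoms: none
Why: Zerovalent palladium, formed from Pd(OAc)2 and PPh3 under CO, adds oxidatively to the benzylic C–Cl bond on ring C, which is activated by the para methoxy group, and the benzylpalladium chloride inserts 15 to give the arylacetyl complex. Base-assisted transmetalation from the ring B boronate and reductive elimination then form the C(=O)–C(ring B) bond. The closest known reaction is the intermolecular carbonylative Suzuki–Miyaura coupling of benzyl chlorides with arylboron reagents to benzyl aryl ketones, run here within one molecule. The 18-membered ring closes end to end: transmetalation gives a 19-membered acyl(aryl)palladacycle that contracts to the carbocycle on reductive elimination, and no stereocentre is formed. The step needs ketone formation in preference to direct coupling to a 17-membered diarylmethane; CO insertion into a benzylpalladium bond is fast at 5 bar while transmetalation of a pinacol boronate is slow, so the acyl complex is the species that meets boron. Ring closure in preference to chain growth is secured by the slow addition, which keeps the stationary concentration low, and by the two diaryl ether hinges and the flexible D–A bridge, which let the chain ends meet without strain. Water is limited to a few equivalents so that hydrolysis of the acyl complex to an arylacetic acid stays slower than the intramolecular transmetalation.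

Step 10
Reactants: 16 macrocyclic deoxybenzoin
Product: 17 tri-O-methylmarchantin H
Conditions: Et3SiH (5 equiv), CF3CO2H/CH2Cl2, 0 °C → rt
Reagents that add atoms: none
Why: Ionic hydrogenation of an aryl ketone: protonation and hydride transfer from silicon give the carbinol, which ionises to a benzylic cation stabilised by the para aryloxy group of ring B and takes a second hydride; any alkene formed by proton loss from that cation is re-protonated and reduced to the same product, and methyl and diaryl ethers are stable to the acid.

Step 11
Reactants: 17 tri-O-methylmarchantin H
Product: 18 marchantin H
Conditions: BBr3 (6 equiv), CH2Cl2, −78 °C → rt; then H2O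
Reagents that add atoms: none
Why: Lewis-acid cleavage of aryl methyl ethers: BBr3 binds each methoxy oxygen and bromide attacks the methyl carbon by SN2; the diaryl ethers offer no sp3 carbon and survive, and the acidic aqueous work-up releases the catechol and phenol without exposing them to base and air.

## Compound list

1 | 3-hydroxybenzyl alcohol | OCc1cccc(O)c1 | starting material
2 | (3-hydroxybenzyl)triphenylphosphonium bromide | [Br-].Oc1cccc(C[P+](c2ccccc2)(c2ccccc2)c2ccccc2)c1 | intermediate
3 | isovanillin (3-hydroxy-4-methoxybenzaldehyde) | COc1ccc(C=O)cc1O | starting material
4 | 4-chlorophenylboronic acid | OB(O)c1ccc(Cl)cc1 | starting material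
5 | 3-(4-chlorophenoxy)-4-methoxybenzaldehyde | COc1ccc(C=O)cc1Oc1ccc(Cl)cc1 | intermediate
6 | potassium 3-[(triphenyl-λ5-phosphanylidene)methyl]phenolate (phenoxide ylide, not isolated) | [K+].[O-]c1cccc(C=P(c2ccccc2)(c2ccccc2)c2ccccc2)c1 | intermediate
7 | 3-{2-[3-(4-chlorophenoxy)-4-methoxyphenyl]ethenyl}phenol (E/Z mixture) | COc1ccc(C=Cc2cccc(O)c2)cc1Oc1ccc(Cl)cc1 | intermediate
8 | 3-{2-[3-(4-chlorophenoxy)-4-methoxyphenyl]ethyl}phenol | COc1ccc(CCc2cccc(O)c2)cc1Oc1ccc(Cl)cc1 | intermediate
9 | 2-bromo-3,4-dimethoxybenzaldehyde | COc1ccc(C=O)c(Br)c1OC | starting material
10 | 2-(3-{2-[3-(4-chlorophenoxy)-4-methoxyphenyl]ethyl}phenoxy)-3,4-dimethoxybenzaldehyde | O=Cc1ccc(OC)c(OC)c1Oc1cccc(c1)CCc1ccc(OC)c(c1)Oc1ccc(Cl)cc1 | intermediate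
11 | 3,4-dimethoxy-2-[3-(2-{4-methoxy-3-[4-(4,4,5,5-tetramethyl-1,3,2-dioxaborolan-2-yl)phenoxy]phenyl}ethyl)phenoxy]benzaldehyde | O=Cc1ccc(OC)c(OC)c1Oc1cccc(c1)CCc1ccc(OC)c(c1)Oc1ccc(cc1)B1OC(C)(C)C(C)(C)O1 | intermediate
12 | {3,4-dimethoxy-2-[3-(2-{4-methoxy-3-[4-(4,4,5,5-tetramethyl-1,3,2-dioxaborolan-2-yl)phenoxy]phenyl}ethyl)phenoxy]phenyl}methanol | OCc1ccc(OC)c(OC)c1Oc1cccc(c1)CCc1ccc(OC)c(c1)Oc1ccc(cc1)B1OC(C)(C)C(C)(C)O1 | intermediate
13 | chlorosulfite ester of 12 (not isolated) | ClS(=O)OCc1ccc(OC)c(OC)c1Oc1cccc(c1)CCc1ccc(OC)c(c1)Oc1ccc(cc1)B1OC(C)(C)C(C)(C)O1 | intermediate
14 | 2-{4-[5-(2-{3-[6-(chloromethyl)-2,3-dimethoxyphenoxy]phenyl}ethyl)-2-methoxyphenoxy]phenyl}-4,4,5,5-tetramethyl-1,3,2-dioxaborolane (seco benzylic chloride arylboronate) | ClCc1ccc(OC)c(OC)c1Oc1cccc(c1)CCc1ccc(OC)c(c1)Oc1ccc(cc1)B1OC(C)(C)C(C)(C)O1 | intermediate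
15 | carbon monoxide | [C-]#[O+] | starting material
16 | macrocyclic deoxybenzoin (tri-O-methylmarchantin H with C=O on the bridge carbon bonded to ring B) | COc1ccc2cc1Oc1ccc(cc1)C(=O)Cc1ccc(OC)c(OC)c1Oc1cccc(c1)CC2 | intermediate
17 | tri-O-methylmarchantin H | COc1ccc2cc1Oc1ccc(cc1)CCc1ccc(OC)c(OC)c1Oc1cccc(c1)CC2 | intermediate
18 | marchantin H | Oc1ccc2cc1Oc1ccc(cc1)CCc1ccc(O)c(O)c1Oc1cccc(c1)CC2 | target

## Step count and least certain steps

Total step count: 11. Longest linear sequence: 10 steps (3 to 18, steps 2 to 11); step 1 is a one-step side branch.

Step 9 (key step). Three processes could defeat it: transmetalation before CO uptake, which contracts the ring by one carbon; intermolecular coupling, which leads to chain growth; and hydrolysis of the acylpalladium intermediate or protodeboronation, which ends the sequence without ring closure. The balance between boronate activation and acyl hydrolysis depends on the small amount of water and cannot be predicted with confidence. Fallback: starting from 10, methylenation with Ph3P=CH2 (MePPh3Br, KOtBu, THF) would give the ring C styrene 2-(3-{2-[3-(4-chlorophenoxy)-4-methoxyphenyl]ethyl}phenoxy)-1-ethenyl-3,4-dimethoxybenzene F1. Anti-Markovnikov hydroboration with 9-borabicyclo[3.3.1]nonane in THF would give the B-alkyl-9-borabicyclononane F2, used without isolation. A high-dilution intramolecular B-alkyl Suzuki–Miyaura coupling with the ring B chloride (Pd(OAc)2, SPhos, K3PO4, THF/H2O, 65 °C) would then close the same 18-membered ring and return to the route at 17, so that steps 6 to 10 are bypassed.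

Step 10. The benzylic cation formed after the first hydride transfer could be captured transannularly by one of the electron-rich rings (Friedel–Crafts alkylation) faster than by the silane, or reduction could stall at the carbinol stage. Fallback: starting from 16, a Wolff–Kishner reduction in the Huang-Minlon manner (N2H4·H2O, KOH, diethylene glycol, 130 → 200 °C) would proceed through the hydrazone F3 and return at 17 by an anionic pathway with no carbocation. Any loss of a methyl ether in the hot alkali would be of no consequence because step 11 removes them all.

Step 5. Substitution at a bromide flanked by two ortho substituents may be slow, so that hydrodebromination of 9 and base-induced disproportionation of the aldehyde compete during long heating. Fallback: starting from 8, a copper-free nucleophilic aromatic substitution on 2-fluoro-3,4-dimethoxybenzaldehyde (K2CO3, DMA, 130 °C), in which the ortho formyl group stabilises the Meisenheimer intermediate, would return at 10 without any new intermediate.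

Step 2. O-Arylation may remain incomplete because protodeboronation and oxidative side reactions of the boronic acid consume it while the ortho methoxy group slows the phenol. Fallback: starting from 3, an Ullmann coupling with 1-chloro-4-iodobenzene (CuCl, 2,2,6,6-tetramethylheptane-3,5-dione, Cs2CO3, NMP, 120 °C), in which only the C–I bond reacts, would return at 5 without any new intermediate.

## Further compounds

F1 | step 9 | 2-(3-{2-[3-(4-chlorophenoxy)-4-methoxyphenyl]ethyl}phenoxy)-1-ethenyl-3,4-dimethoxybenzene | C=Cc1ccc(OC)c(OC)c1Oc1cccc(c1)CCc1ccc(OC)c(c1)Oc1ccc(Cl)cc1
F2 | step 9 | 9-{2-[2-(3-{2-[3-(4-chlorophenoxy)-4-methoxyphenyl]ethyl}phenoxy)-3,4-dimethoxyphenyl]ethyl}-9-borabicyclo[3.3.1]nonane | B1(CCc2ccc(OC)c(OC)c2Oc2cccc(c2)CCc2ccc(OC)c(c2)Oc2ccc(Cl)cc2)C2CCCC1CCC2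
F3 | step 10 | hydrazone of macrocyclic deoxybenzoin 16 (mixture of C=N isomers) | COc1ccc2cc1Oc1ccc(cc1)C(=NN)Cc1ccc(OC)c(OC)c1Oc1cccc(c1)CC2
F0 | step 5 | none | none
F0 | step 2 | none | none
A1 | alternative 1 | 18-membered macrolactone, ring A aryl ester of the ring D arylacetic acid, di-O-methyl | O=C1Cc2cccc(c2)Oc2c(OC)c(OC)ccc2CCc2ccc(cc2)Oc2ccccc2O1
A2 | alternative 1 | macrocyclic 4-hydroxydeoxybenzoin with the ketone on the D–A bridge carbon bonded to ring A | Oc1ccc2cc1Oc1ccc(cc1)CCc1ccc(OC)c(OC)c1Oc1cccc(c1)CC2=O
A3 | alternative 2 | seco ring C phenol with tethered 3-chloro-5-alkylcyclohex-2-enone, racemic, one enantiomer drawn | O=C1C=C(Cl)C[C@H](C1)CCc1ccc(OC)c(c1)Oc1ccc(cc1)CCc1ccc(OC)c(OC)c1O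
A4 | alternative 2 | macrocyclic 3-aryloxycyclohex-2-enone, racemic, one enantiomer drawn | O=C1C=C2C[C@H](C1)CCc1ccc(OC)c(c1)Oc1ccc(cc1)CCc1ccc(OC)c(OC)c1O2
A5 | alternative 3 | seco bis(phenol) with 2,6-dibromophenol ring A and 2,6-dichlorophenol ring B | Oc1c(Br)cc(cc1Br)CCc1cccc(c1)Oc1c(OC)c(OC)ccc1CCc1cc(Cl)c(O)c(Cl)c1
A6 | alternative 3 | bromo dichloro di-O-methyl macrocyclic diaryl ether | Oc1c(Br)cc2cc1Oc1c(Cl)cc(cc1Cl)CCc1ccc(OC)c(OC)c1Oc1cccc(c1)CC2
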